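**Plan**

- Numbering: C1 (alkyne CH) to C15 (ethyl CH3). The retrosynthesis first removes the C6 acetate, the C12 bromide (back to the inverted alcohol) and the enyne (C2–C3, then C3=C4). It then cuts C14–C15, C13=C14 (back to a lactone carbonyl), the lactone C13–O7 bond, and last C8–C9 and C10–C11.
- Enabling feature: in the oxocene ring (O, C7–C13) the C9=C10 Z-alkene lies between two CH2 groups (C8, C11), each next to an oxygen-bearing stereocentre (C7, C12). C7–C13 is therefore a C7–C8 epoxide and a C11–C12 glycidic ester (C13 = carboxyl) stitched together by acetylene.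
- Forward: the chain C4–C13 is joined in one flask (epoxide + acetylene + glycidate) and the alkyne is semi-reduced. The only ring, the eight-membered oxocene, is closed by lactonisation (C13–O–C7). The lactone carbon is then turned into the ethyl-bearing ether carbon, followed by bromide, enyne and acetate.
- Stereochemistry: C7 from a Sharpless kinetic resolution; C6 by Mitsunobu inversion; C12 from methyl (R)-glycidate, inverted at the bromination; C13 by silicon-tethered hydride delivery from O12; 9Z from Lindlar reduction; 3E from Takai olefination.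

Key step: step 8

Remark: the target is taken as (3E,6R,7R,9Z,12S,13R), so the C7 side chain and the C13 ethyl group are cis on the ring and the C12 bromine is trans to both. In step 4 the unreacted (R)-enantiomer of 5 is removed by chromatography.

**Step 1**
Reactants: 1 propane-1,3-diol
Product: 2 3-(4-methoxybenzyloxy)propan-1-ol
Conditions: NaH, 4-methoxybenzyl chloride, n-Bu4NI (cat.), THF, 0 °C → rt (diol in excess)
Reagents that add atoms: 4-methoxybenzyl chloride, COc1ccc(CCl)cc1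
Why: Williamson etherification, where excess diol should favour the mono-ether.

**Step 2**
Reactants: 2 3-(4-methoxybenzyloxy)propan-1-ol
Product: 3 3-(4-methoxybenzyloxy)propanal
Conditions: TEMPO (cat.), PhI(OAc)2, CH2Cl2, rt
Reagents that add atoms: none
Why: Nitroxyl-catalysed oxidation of a primary alcohol stops at the aldehyde and leaves the benzylic ether alone.

**Step 3**
Reactants: 3 3-(4-methoxybenzyloxy)propanal; 4 vinylmagnesium bromide
Product: 5 (±)-5-(4-methoxybenzyloxy)pent-1-en-3-ol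
Conditions: CH2=CHMgBr, THF, −78 → 0 °C; aq. NH4Cl
Reagents that add atoms: none
Why: Grignard 1,2-addition gives the racemic secondary allylic alcohol needed for the resolution.

**Step 4**
Reactants: 5 (±)-5-(4-methoxybenzyloxy)pent-1-en-3-ol
Product: 6 (1S)-3-(4-methoxybenzyloxy)-1-[(2R)-oxiran-2-yl]propan-1-ol (erythro; 6S,7R)
Conditions: Ti(OiPr)4, L-(+)-DIPT, t-BuOOH (0.45 equiv), 4 Å MS, CH2Cl2, −20 °C
Reagents that add atoms: tert-butyl hydroperoxide, CC(C)(C)OO
Why: Sharpless kinetic resolution, in which the L-tartrate catalyst should epoxidise the (S)-alcohol fast and on the face that gives the erythro epoxy alcohol, setting C7 as R.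

**Step 5**
Reactants: 6 erythro epoxy alcohol
Product: 7 (1R)-3-(4-methoxybenzyloxy)-1-[(2R)-oxiran-2-yl]propyl 4-nitrobenzoate
Conditions: 4-O2NC6H4CO2H, PPh3, DIAD, toluene, 0 °C → rt
Reagents that add atoms: 4-nitrobenzoic acid, OC(=O)c1ccc(cc1)[N+](=O)[O-]
Why: Mitsunobu esterification displaces the activated C6 oxygen by SN2, inverting C6 from S to R without touching the epoxide.

**Step 6**
Reactants: 7 inverted 4-nitrobenzoate
Product: 8 (1R)-3-(4-methoxybenzyloxy)-1-[(2R)-oxiran-2-yl]propan-1-ol (threo; 6R,7R)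
Conditions: K2CO3 (cat.), MeOH, 0 °C
Reagents that add atoms: none
Why: Base-catalysed transesterification of the activated aryl ester frees the alcohol, and at 0 °C it should outrun epoxide migration.

**Step 7**
Reactants: 8 threo epoxy alcohol
Product: 9 (2R)-2-[(1R)-1-(tert-butyldimethylsilyloxy)-3-(4-methoxybenzyloxy)propyl]oxirane
Conditions: TBSCl, imidazole, DMF, rt
Reagents that add atoms: tert-butyldimethylsilyl chloride, CC(C)(C)[Si](C)(C)Cl
Why: Imidazole-promoted silylation of the secondary alcohol under conditions that leave a terminal epoxide intact.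

**Step 8**
Reactants: 9 silyloxy epoxide; 10 acetylene; 11 methyl (R)-glycidate
Product: 16 methyl (2R,7R,8R)-8-(tert-butyldimethylsilyloxy)-2-hydroxy-10-(4-methoxybenzyloxy)-7-(trimethylsilyloxy)dec-4-ynoate, via lithium acetylide 12 (not isolated), via alkoxytrifluoroborate 13 (not isolated), via silyl ether 14 (not isolated), via alkynyllithium 15 (not isolated)
Conditions: n-BuLi, THF, −78 °C; BF3·OEt2, then 9, −78 °C; TMSOTf, Et3N, −78 → −40 °C; n-BuLi, −78 °C; BF3·OEt2, then 11, −78 °C; aq. NaHCO3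
Reagents that add atoms: trimethylsilyl trifluoromethanesulfonate, C[Si](C)(C)OS(=O)(=O)C(F)(F)F
Why: Proposed new method: monolithium acetylide 12, as its BF3 ate complex, should open the BF3-coordinated epoxide 9 by SN2 attack at the unsubstituted C8 to give the boron-bound C7 alkoxide 13, which TMSOTf should convert into silyl ether 14 while Et3N sequesters the released BF3; the remaining acetylenic C–H is then lithiated (15) and the same BF3-assisted SN2 opening is repeated at the CH2 terminus (C11) of glycidate 11. The closest known reaction type is the Yamaguchi–Hirao alkynylation of terminal epoxides, known for each opening taken singly but not with acetylene as a two-fold donor and an oxygen capping in between in one flask. No ring is closed and no stereocentre is created, since both C–C bonds form at CH2 carbons: C6 and C7 keep the configuration of 9 and C12 that of 11. Regioselectivity for the terminal carbons follows from the SN2 character of the Lewis-acid-assisted opening, reinforced by the branched silyloxy-bearing C6 next to C7 and by the ester, which deactivates C12 of 11. Chemoselectivity for epoxide over ester rests on the low temperature and the attenuated basicity of the alkynyl–boron species, and differentiation of the two oxygens rests on silylating O7 before O12 exists; boron binding of the first alkoxide should also suppress migration of the C6 silyl group.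

**Step 9**
Reactants: 16 hydroxy ester
Product: 17 methyl (2R,7R,8R)-8-(tert-butyldimethylsilyloxy)-10-(4-methoxybenzyloxy)-2-(triethylsilyloxy)-7-(trimethylsilyloxy)dec-4-ynoate
Conditions: TESOTf, 2,6-lutidine, CH2Cl2, −78 °C
Reagents that add atoms: triethylsilyl trifluoromethanesulfonate, CC[Si](CC)(CC)OS(=O)(=O)C(F)(F)F
Why: Silyl triflate silylation caps the α-hydroxy ester oxygen (O12) with a group of intermediate lability between the O7 trimethylsilyl and O6 tert-butyldimethylsilyl ethers.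

**Step 10**
Reactants: 17 tris-silyl alkynoate
Product: 18 methyl (2R,4Z,7R,8R)-8-(tert-butyldimethylsilyloxy)-10-(4-methoxybenzyloxy)-2-(triethylsilyloxy)-7-(trimethylsilyloxy)dec-4-enoate
Conditions: H2 (1 atm), Pd/CaCO3 poisoned with Pb(OAc)2, quinoline, EtOAc, rt
Reagents that add atoms: none
Why: Lindlar semi-hydrogenation adds H2 syn to the alkyne and stops at the Z-alkene (C9=C10) without cleaving the benzylic ether.

**Step 11**
Reactants: 18 Z-alkenoate
Product: 19 (2R,4Z,7R,8R)-8-(tert-butyldimethylsilyloxy)-7-hydroxy-10-(4-methoxybenzyloxy)-2-(triethylsilyloxy)dec-4-enoic acid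
Conditions: LiOH, THF/MeOH/H2O, 0 °C → rt; aq. HCl to pH 4
Reagents that add atoms: lithium hydroxide, [Li+].[OH-]
Why: Saponification of the activated methyl ester, with the base-labile trimethylsilyl ether at O7 cleaved in the same medium while the bulkier silyl ethers should persist.

**Step 12**
Reactants: 19 hydroxy acid
Product: 21 (3R,5Z,8R)-8-[(1R)-1-(tert-butyldimethylsilyloxy)-3-(4-methoxybenzyloxy)propyl]-3-(triethylsilyloxy)-3,4,7,8-tetrahydro-2H-oxocin-2-one, via mixed anhydride 20 (not isolated)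
Conditions: 2,4,6-Cl3C6H2COCl, Et3N, THF, rt; then slow addition to DMAP, toluene, 80 °C (high dilution)
Reagents that add atoms: none
Why: Yamaguchi lactonisation; the Z-alkene brings O7 and the activated C13 carboxyl together, so the eight-membered ring should close with retention at C7.

**Step 13**
Reactants: 21 lactone
Product: 22 (3R,5Z,8R)-8-[(1R)-1-(tert-butyldimethylsilyloxy)-3-(4-methoxybenzyloxy)propyl]-2-methylidene-3-(triethylsilyloxy)-3,4,7,8-tetrahydro-2H-oxocine
Conditions: Cp2TiMe2, toluene, 70 °C, dark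
Reagents that add atoms: dimethyltitanocene, [CH3-].[CH3-].c1cc[cH-]c1.c1cc[cH-]c1.[Ti+4]
Why: Petasis methylenation; the thermally formed titanium methylidene olefinates the lactone carbonyl to the exocyclic enol ether (C13=C14) under non-acidic conditions.

**Step 14**
Reactants: 22 enol ether
Product: 23 (3R,5Z,8R)-8-[(1R)-1-(tert-butyldimethylsilyloxy)-3-(4-methoxybenzyloxy)propyl]-2-methylidene-3,4,7,8-tetrahydro-2H-oxocin-3-ol
Conditions: TBAF, THF, −20 °C
Reagents that add atoms: none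
Why: Fluoride desilylation under basic conditions that spare the acid-sensitive enol ether; a secondary triethylsilyl ether should cleave far faster than the hindered secondary tert-butyldimethylsilyl ether.

**Step 15**
Reactants: 23 hydroxy enol ether
Product: 26 (2R,3R,5Z,8R)-8-[(1R)-1-(tert-butyldimethylsilyloxy)-3-(4-methoxybenzyloxy)propyl]-2-(hydroxymethyl)-3,4,7,8-tetrahydro-2H-oxocin-3-ol, via dimethylsilyl ether 24 (not isolated), via cyclic siloxane 25 (not isolated)
Conditions: (HMe2Si)2NH, rt, then evaporation; Pt2[(CH2=CHSiMe2)2O]3 (cat.), THF, rt → 50 °C; H2O2, KF, KHCO3, THF/MeOH, rt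
Reagents that add atoms: hydrogen peroxide, OO; 1,1,3,3-tetramethyldisilazane, C[SiH](C)N[SiH](C)C (its silicon is carried only in 24 and 25)
Why: Tamao intramolecular hydrosilylation–oxidation; the O12–SiMe2H tether should put silicon on C14 and hydrogen on C13 through the five-membered mode in the conformer with C12–H near the enol-ether plane (least 1,2-allylic strain), giving the cis-fused siloxane and hence C13–CH2OH cis to O12 (13R), with the electron-rich 1,1-disubstituted enol ether reacting in preference to the ring Z-alkene.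

**Step 16**
Reactants: 26 diol
Product: 27 [(2R,3R,5Z,8R)-8-[(1R)-1-(tert-butyldimethylsilyloxy)-3-(4-methoxybenzyloxy)propyl]-3-hydroxy-3,4,7,8-tetrahydro-2H-oxocin-2-yl]methyl 4-methylbenzenesulfonate
Conditions: TsCl, Et3N, DMAP (cat.), CH2Cl2, 0 °C
Reagents that add atoms: 4-toluenesulfonyl chloride, Cc1ccc(cc1)S(Cl)(=O)=O
Why: Sulfonylation is selective for the primary C14 hydroxyl over the hindered secondary ring hydroxyl.

**Step 17**
Reactants: 27 primary tosylate
Product: 28 (2R,3R,5Z,8R)-8-[(1R)-1-(tert-butyldimethylsilyloxy)-3-(4-methoxybenzyloxy)propyl]-2-ethyl-3,4,7,8-tetrahydro-2H-oxocin-3-ol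
Conditions: Me2CuLi (from CuI and MeLi, excess), Et2O, −20 → 0 °C
Reagents that add atoms: lithium dimethylcuprate, [Li+].C[Cu-]C
Why: Cuprate SN2 displacement of the primary sulfonate forms C14–C15 (the ethyl group) without touching C12 or C13, one extra equivalent being consumed by the free hydroxyl.

**Step 18**
Reactants: 28 ring alcohol
Product: 29 (2R,3S,5Z,8R)-3-bromo-8-[(1R)-1-(tert-butyldimethylsilyloxy)-3-(4-methoxybenzyloxy)propyl]-2-ethyl-3,4,7,8-tetrahydro-2H-oxocine
Conditions: CBr4, P(n-C8H17)3, toluene, 70 °C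
Reagents that add atoms: carbon tetrabromide, BrC(Br)(Br)Br
Why: Appel-type bromination; bromide displaces the alkoxyphosphonium at C12 by SN2, inverting 12R to 12S and placing bromine trans to the ethyl group.

**Step 19**
Reactants: 29 bromo ether
Product: 30 (3R)-3-[(2R,4Z,7S,8R)-7-bromo-8-ethyl-3,6,7,8-tetrahydro-2H-oxocin-2-yl]-3-(tert-butyldimethylsilyloxy)propan-1-ol
Conditions: DDQ, CH2Cl2/pH 7 buffer, 0 °C → rt
Reagents that add atoms: none
Why: Oxidative cleavage of the 4-methoxybenzyl ether frees the C4 hydroxyl and leaves the silyl ether, alkene and bromide untouched.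

**Step 20**
Reactants: 30 primary alcohol
Product: 31 (3R)-3-[(2R,4Z,7S,8R)-7-bromo-8-ethyl-3,6,7,8-tetrahydro-2H-oxocin-2-yl]-3-(tert-butyldimethylsilyloxy)propanal
Conditions: Dess–Martin periodinane, NaHCO3, CH2Cl2, rt
Reagents that add atoms: none
Why: Buffered periodinane oxidation gives the β-silyloxy aldehyde without elimination.

**Step 21**
Reactants: 31 aldehyde
Product: 32 tert-butyl{[(1R,3E)-1-[(2R,4Z,7S,8R)-7-bromo-8-ethyl-3,6,7,8-tetrahydro-2H-oxocin-2-yl]-4-iodobut-3-en-1-yl]oxy}dimethylsilane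
Conditions: CrCl2, CHI3, THF/dioxane, 0 °C → rt
Reagents that add atoms: iodoform, IC(I)I
Why: Takai olefination; the geminal dichromium species from iodoform adds to the aldehyde and eliminates anti to give the E-vinyl iodide (C3=C4), and an unactivated secondary bromide is not reduced by CrCl2.

**Step 22**
Reactants: 32 E-vinyl iodide
Product: 33 tert-butyl{[(1R,3E)-1-[(2R,4Z,7S,8R)-7-bromo-8-ethyl-3,6,7,8-tetrahydro-2H-oxocin-2-yl]-6-(trimethylsilyl)hex-3-en-5-yn-1-yl]oxy}dimethylsilane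
Conditions: Me3SiC≡CH, Pd(PPh3)2Cl2 (cat.), CuI (cat.), Et3N, THF, rt
Reagents that add atoms: trimethylsilylacetylene, C#C[Si](C)(C)C
Why: Sonogashira coupling forms C2–C3 with retention of the E-geometry; the alkyl bromide does not undergo oxidative addition at room temperature.

**Step 23**
Reactants: 33 silyl enyne
Product: 34 (1R,3E)-1-[(2R,4Z,7S,8R)-7-bromo-8-ethyl-3,6,7,8-tetrahydro-2H-oxocin-2-yl]hex-3-en-5-yn-1-ol
Conditions: TBAF, THF, 0 °C → rt
Reagents that add atoms: none
Why: Fluoride removes the alkynyl trimethylsilyl group and the O6 silyl ether in one operation.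

**Step 24**
Reactants: 34 hydroxy enyne
Product: 35 (1R,3E)-1-[(2R,4Z,7S,8R)-7-bromo-8-ethyl-3,6,7,8-tetrahydro-2H-oxocin-2-yl]hex-3-en-5-yn-1-yl acetate (target)
Conditions: Ac2O, pyridine, DMAP (cat.), CH2Cl2, rt
Reagents that add atoms: acetic anhydride, CC(=O)OC(C)=O
Why: DMAP-catalysed acylation of the only free hydroxyl (O6) completes the target.

**Compound list**

1 | propane-1,3-diol | OCCCO | starting material
2 | 3-(4-methoxybenzyloxy)propan-1-ol | COc1ccc(COCCCO)cc1 | intermediate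
3 | 3-(4-methoxybenzyloxy)propanal | COc1ccc(COCCC=O)cc1 | intermediate
4 | vinylmagnesium bromide | C=C[Mg]Br | starting material
5 | (±)-5-(4-methoxybenzyloxy)pent-1-en-3-ol | COc1ccc(COCCC(O)C=C)cc1 | intermediate
6 | (1S)-3-(4-methoxybenzyloxy)-1-[(2R)-oxiran-2-yl]propan-1-ol | COc1ccc(COCC[C@H](O)[C@H]2CO2)cc1 | intermediate
7 | (1R)-3-(4-methoxybenzyloxy)-1-[(2R)-oxiran-2-yl]propyl 4-nitrobenzoate | COc1ccc(COCC[C@@H](OC(=O)c2ccc(cc2)[N+](=O)[O-])[C@H]2CO2)cc1 | intermediate
8 | (1R)-3-(4-methoxybenzyloxy)-1-[(2R)-oxiran-2-yl]propan-1-ol | COc1ccc(COCC[C@@H](O)[C@H]2CO2)cc1 | intermediate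
9 | (2R)-2-[(1R)-1-(tert-butyldimethylsilyloxy)-3-(4-methoxybenzyloxy)propyl]oxirane | COc1ccc(COCC[C@@H](O[Si](C)(C)C(C)(C)C)[C@H]2CO2)cc1 | intermediate
10 | acetylene | C#C | starting material
11 | methyl (R)-glycidate [methyl (2R)-oxirane-2-carboxylate] | COC(=O)[C@H]1CO1 | starting material
12 | lithium acetylide | [Li]C#C | intermediate
13 | lithium trifluoro{[(4R,5R)-5-(tert-butyldimethylsilyloxy)-7-(4-methoxybenzyloxy)hept-1-yn-4-yl]oxy}borate | [Li+].COc1ccc(COCC[C@@H](O[Si](C)(C)C(C)(C)C)[C@H](O[B-](F)(F)F)CC#C)cc1 | intermediate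
14 | (4R,5R)-5-(tert-butyldimethylsilyloxy)-7-(4-methoxybenzyloxy)-4-(trimethylsilyloxy)hept-1-yne | COc1ccc(COCC[C@@H](O[Si](C)(C)C(C)(C)C)[C@H](O[Si](C)(C)C)CC#C)cc1 | intermediate
15 | [(4R,5R)-5-(tert-butyldimethylsilyloxy)-7-(4-methoxybenzyloxy)-4-(trimethylsilyloxy)hept-1-yn-1-yl]lithium | COc1ccc(COCC[C@@H](O[Si](C)(C)C(C)(C)C)[C@H](O[Si](C)(C)C)CC#C[Li])cc1 | intermediate
16 | methyl (2R,7R,8R)-8-(tert-butyldimethylsilyloxy)-2-hydroxy-10-(4-methoxybenzyloxy)-7-(trimethylsilyloxy)dec-4-ynoate | COc1ccc(COCC[C@@H](O[Si](C)(C)C(C)(C)C)[C@H](O[Si](C)(C)C)CC#CC[C@@H](O)C(=O)OC)cc1 | intermediate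
17 | methyl (2R,7R,8R)-8-(tert-butyldimethylsilyloxy)-10-(4-methoxybenzyloxy)-2-(triethylsilyloxy)-7-(trimethylsilyloxy)dec-4-ynoate | COc1ccc(COCC[C@@H](O[Si](C)(C)C(C)(C)C)[C@H](O[Si](C)(C)C)CC#CC[C@@H](O[Si](CC)(CC)CC)C(=O)OC)cc1 | intermediate
18 | methyl (2R,4Z,7R,8R)-8-(tert-butyldimethylsilyloxy)-10-(4-methoxybenzyloxy)-2-(triethylsilyloxy)-7-(trimethylsilyloxy)dec-4-enoate | COc1ccc(COCC[C@@H](O[Si](C)(C)C(C)(C)C)[C@H](O[Si](C)(C)C)C/C=C\C[C@@H](O[Si](CC)(CC)CC)C(=O)OC)cc1 | intermediate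
19 | (2R,4Z,7R,8R)-8-(tert-butyldimethylsilyloxy)-7-hydroxy-10-(4-methoxybenzyloxy)-2-(triethylsilyloxy)dec-4-enoic acid | COc1ccc(COCC[C@@H](O[Si](C)(C)C(C)(C)C)[C@H](O)C/C=C\C[C@@H](O[Si](CC)(CC)CC)C(=O)O)cc1 | intermediate
20 | mixed anhydride of 19 with 2,4,6-trichlorobenzoic acid | COc1ccc(COCC[C@@H](O[Si](C)(C)C(C)(C)C)[C@H](O)C/C=C\C[C@@H](O[Si](CC)(CC)CC)C(=O)OC(=O)c2c(Cl)cc(Cl)cc2Cl)cc1 | intermediate
21 | (3R,5Z,8R)-8-[(1R)-1-(tert-butyldimethylsilyloxy)-3-(4-methoxybenzyloxy)propyl]-3-(triethylsilyloxy)-3,4,7,8-tetrahydro-2H-oxocin-2-one | COc1ccc(COCC[C@@H](O[Si](C)(C)C(C)(C)C)[C@H]2C/C=C\C[C@@H](O[Si](CC)(CC)CC)C(=O)O2)cc1 | intermediate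
22 | (3R,5Z,8R)-8-[(1R)-1-(tert-butyldimethylsilyloxy)-3-(4-methoxybenzyloxy)propyl]-2-methylidene-3-(triethylsilyloxy)-3,4,7,8-tetrahydro-2H-oxocine | COc1ccc(COCC[C@@H](O[Si](C)(C)C(C)(C)C)[C@H]2C/C=C\C[C@@H](O[Si](CC)(CC)CC)C(=C)O2)cc1 | intermediate
23 | (3R,5Z,8R)-8-[(1R)-1-(tert-butyldimethylsilyloxy)-3-(4-methoxybenzyloxy)propyl]-2-methylidene-3,4,7,8-tetrahydro-2H-oxocin-3-ol | COc1ccc(COCC[C@@H](O[Si](C)(C)C(C)(C)C)[C@H]2C/C=C\C[C@@H](O)C(=C)O2)cc1 | intermediate
24 | dimethylsilyl ether of 23 (O12–SiMe2H) | COc1ccc(COCC[C@@H](O[Si](C)(C)C(C)(C)C)[C@H]2C/C=C\C[C@@H](O[SiH](C)C)C(=C)O2)cc1 | intermediate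
25 | cis-fused bicyclic siloxane (five-membered ring O12–SiMe2–C14H2–C13–C12 fused to the oxocene; O12 and C14 cis; 12R,13S) | COc1ccc(COCC[C@@H](O[Si](C)(C)C(C)(C)C)[C@H]2C/C=C\C[C@H]3O[Si](C)(C)C[C@H]3O2)cc1 | intermediate
26 | (2R,3R,5Z,8R)-8-[(1R)-1-(tert-butyldimethylsilyloxy)-3-(4-methoxybenzyloxy)propyl]-2-(hydroxymethyl)-3,4,7,8-tetrahydro-2H-oxocin-3-ol | COc1ccc(COCC[C@@H](O[Si](C)(C)C(C)(C)C)[C@H]2C/C=C\C[C@@H](O)[C@@H](CO)O2)cc1 | intermediate
27 | [(2R,3R,5Z,8R)-8-[(1R)-1-(tert-butyldimethylsilyloxy)-3-(4-methoxybenzyloxy)propyl]-3-hydroxy-3,4,7,8-tetrahydro-2H-oxocin-2-yl]methyl 4-methylbenzenesulfonate | COc1ccc(COCC[C@@H](O[Si](C)(C)C(C)(C)C)[C@H]2C/C=C\C[C@@H](O)[C@@H](COS(=O)(=O)c3ccc(C)cc3)O2)cc1 | intermediate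
28 | (2R,3R,5Z,8R)-8-[(1R)-1-(tert-butyldimethylsilyloxy)-3-(4-methoxybenzyloxy)propyl]-2-ethyl-3,4,7,8-tetrahydro-2H-oxocin-3-ol | COc1ccc(COCC[C@@H](O[Si](C)(C)C(C)(C)C)[C@H]2C/C=C\C[C@@H](O)[C@@H](CC)O2)cc1 | intermediate
29 | (2R,3S,5Z,8R)-3-bromo-8-[(1R)-1-(tert-butyldimethylsilyloxy)-3-(4-methoxybenzyloxy)propyl]-2-ethyl-3,4,7,8-tetrahydro-2H-oxocine | COc1ccc(COCC[C@@H](O[Si](C)(C)C(C)(C)C)[C@H]2C/C=C\C[C@H](Br)[C@@H](CC)O2)cc1 | intermediate
30 | (3R)-3-[(2R,4Z,7S,8R)-7-bromo-8-ethyl-3,6,7,8-tetrahydro-2H-oxocin-2-yl]-3-(tert-butyldimethylsilyloxy)propan-1-ol | OCC[C@@H](O[Si](C)(C)C(C)(C)C)[C@H]1C/C=C\C[C@H](Br)[C@@H](CC)O1 | intermediate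
31 | (3R)-3-[(2R,4Z,7S,8R)-7-bromo-8-ethyl-3,6,7,8-tetrahydro-2H-oxocin-2-yl]-3-(tert-butyldimethylsilyloxy)propanal | O=CC[C@@H](O[Si](C)(C)C(C)(C)C)[C@H]1C/C=C\C[C@H](Br)[C@@H](CC)O1 | intermediate
32 | tert-butyl{[(1R,3E)-1-[(2R,4Z,7S,8R)-7-bromo-8-ethyl-3,6,7,8-tetrahydro-2H-oxocin-2-yl]-4-iodobut-3-en-1-yl]oxy}dimethylsilane | I/C=C/C[C@@H](O[Si](C)(C)C(C)(C)C)[C@H]1C/C=C\C[C@H](Br)[C@@H](CC)O1 | intermediate
33 | tert-butyl{[(1R,3E)-1-[(2R,4Z,7S,8R)-7-bromo-8-ethyl-3,6,7,8-tetrahydro-2H-oxocin-2-yl]-6-(trimethylsilyl)hex-3-en-5-yn-1-yl]oxy}dimethylsilane | C[Si](C)(C)C#C/C=C/C[C@@H](O[Si](C)(C)C(C)(C)C)[C@H]1C/C=C\C[C@H](Br)[C@@H](CC)O1 | intermediate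
34 | (1R,3E)-1-[(2R,4Z,7S,8R)-7-bromo-8-ethyl-3,6,7,8-tetrahydro-2H-oxocin-2-yl]hex-3-en-5-yn-1-ol | C#C/C=C/C[C@@H](O)[C@H]1C/C=C\C[C@H](Br)[C@@H](CC)O1 | intermediate
35 | (1R,3E)-1-[(2R,4Z,7S,8R)-7-bromo-8-ethyl-3,6,7,8-tetrahydro-2H-oxocin-2-yl]hex-3-en-5-yn-1-yl acetate | C#C/C=C/C[C@@H](OC(C)=O)[C@H]1C/C=C\C[C@H](Br)[C@@H](CC)O1 | target

**Count and risks**

Total steps: 24. Longest linear sequence: 24 steps (1 → 35); acetylene 10 and glycidate 11 enter at step 8.

Step 8 (new one-flask method). The boron-bound C7 alkoxide may escape silylation, or the second lithiation may be upset by boron and silicon by-products, so that the two oxygens are not differentiated or acetylene is alkylated only once. The fallback uses known chemistry, sets out from 9 and comes back at 16. The two epoxide openings are run as separate Yamaguchi–Hirao alkynylations with isolation in between. Epoxide 9 is opened with HC≡CLi/BF3·OEt2 in THF at −78 °C and worked up to (4R,5R)-5-(tert-butyldimethylsilyloxy)-7-(4-methoxybenzyloxy)hept-1-yn-4-ol F1. This is silylated with TMSCl/Et3N in CH2Cl2 to give 14 as an isolated compound. Lithiation of 14 with n-BuLi and addition to 11 with BF3·OEt2 at −78 °C then gives 16.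

Step 15 (tethered hydrosilylation). Hydride may be delivered to the wrong face of C13 (trans-fused siloxane), or the tethered silane may add to the homoallylic ring alkene. The fallback sets out from 22 and comes back at 28; it gives up the tether for reagent-approach control. Hydroboration of the enol ether of 22 with 9-BBN (THF, 0 °C → rt), then NaBO3 oxidation, should place boron on C14 from the face opposite the O12 silyl ether. This gives the C14 primary alcohol F2 with the triethylsilyl ether intact. Tosylation (TsCl, pyridine) gives the tosylate F3, Me2CuLi gives the ethyl compound F4, and PPTS in MeOH removes the triethylsilyl group to give 28.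

Step 18 (bromination with inversion). Elimination toward the ring alkene, or participation of the ring oxygen, may compete during phosphonium activation of the hindered C12 alcohol. The fallback sets out from 28 and comes back at 29; it separates activation from displacement. ClCH2SO2Cl and 2,6-lutidine in CH2Cl2 at 0 °C give the chloromethanesulfonate F5, which n-Bu4NBr in toluene at 80 °C should displace by SN2 with inversion to give 29.

**Further compounds**

F1 | step 8 | (4R,5R)-5-(tert-butyldimethylsilyloxy)-7-(4-methoxybenzyloxy)hept-1-yn-4-ol | COc1ccc(COCC[C@@H](O[Si](C)(C)C(C)(C)C)[C@H](O)CC#C)cc1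
F2 | step 15 | [(2R,3R,5Z,8R)-8-[(1R)-1-(tert-butyldimethylsilyloxy)-3-(4-methoxybenzyloxy)propyl]-3-(triethylsilyloxy)-3,4,7,8-tetrahydro-2H-oxocin-2-yl]methanol | COc1ccc(COCC[C@@H](O[Si](C)(C)C(C)(C)C)[C@H]2C/C=C\C[C@@H](O[Si](CC)(CC)CC)[C@@H](CO)O2)cc1
F3 | step 15 | [(2R,3R,5Z,8R)-8-[(1R)-1-(tert-butyldimethylsilyloxy)-3-(4-methoxybenzyloxy)propyl]-3-(triethylsilyloxy)-3,4,7,8-tetrahydro-2H-oxocin-2-yl]methyl 4-methylbenzenesulfonate | COc1ccc(COCC[C@@H](O[Si](C)(C)C(C)(C)C)[C@H]2C/C=C\C[C@@H](O[Si](CC)(CC)CC)[C@@H](COS(=O)(=O)c3ccc(C)cc3)O2)cc1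
F4 | step 15 | {[(2R,3R,5Z,8R)-8-[(1R)-1-(tert-butyldimethylsilyloxy)-3-(4-methoxybenzyloxy)propyl]-2-ethyl-3,4,7,8-tetrahydro-2H-oxocin-3-yl]oxy}triethylsilane | COc1ccc(COCC[C@@H](O[Si](C)(C)C(C)(C)C)[C@H]2C/C=C\C[C@@H](O[Si](CC)(CC)CC)[C@@H](CC)O2)cc1
F5 | step 18 | (2R,3R,5Z,8R)-8-[(1R)-1-(tert-butyldimethylsilyloxy)-3-(4-methoxybenzyloxy)propyl]-2-ethyl-3,4,7,8-tetrahydro-2H-oxocin-3-yl chloromethanesulfonate | COc1ccc(COCC[C@@H](O[Si](C)(C)C(C)(C)C)[C@H]2C/C=C\C[C@@H](OS(=O)(=O)CCl)[C@@H](CC)O2)cc1
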